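**Strategy.** Ring A is disconnected at C1–C10 and C3–C4 (labdane numbering), which leaves ring B carrying a C4–C5–C10 triad of two 1,3-related nucleophilic carbons and a C1–C2–C3 dielectrophile. The key step is a one-flask [3+3] annulation: a dianion (cross-conjugated ketone enolate at C10, malonate anion at C4) is alkylated at C10 by 1-chloro-3-iodopropane and then closes ring A at C4, setting the quaternary C10 and the trans ring fusion. Its precursor is a 5-malonyl-2,6-dimethylcyclohex-2-enone made from (R)-carvone, whose enone carbons become C9, C10 and C5 and whose isopropenyl group relays chirality before it is excised. C4 methylation and a B-alkyl Suzuki coupling at C9 finish the skeleton.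

Key step: step 4

Remark on the chemistry: positions are given in labdane numbering (ring A = C1–C5 and C10, ring B = C5–C10, C20 on C10, C17 on C8, C18 alpha and C19 beta on C4); carbons whose configuration is not controlled and is erased later are written without a stereodescriptor; anions formed by simple deprotonation are treated as salts of the numbered compounds; (E)-3-methylpent-2-en-4-yn-1-ol is assumed to be purchasable as the single E isomer.

Step 1
Reactants: 1 (R)-(−)-carvone
Product: 2 (5R,6S)-2,6-dimethyl-5-(prop-1-en-2-yl)cyclohex-2-en-1-one (trans-6-methylcarvone; the 6R epimer is carried along)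
Conditions: LDA, THF, −78 °C; MeI, −78 to 0 °C
Reagents that add atoms: iodomethane (CI)
Why: Kinetic enolate alkylation: LDA removes the only alpha-prime proton of the enone to give the cross-conjugated enolate, which is methylated mainly anti to the isopropenyl group, and the configuration of this new centre is immaterial because the carbon becomes sp2 in step 3.

Step 2
Reactants: 2 trans-6-methylcarvone, 3 dimethyl malonate
Product: 4 dimethyl 2-[(1R,5R)-2,4-dimethyl-3-oxo-5-(prop-1-en-2-yl)cyclohexyl]propanedioate (epimers at ring C2 and C4)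
Conditions: NaOMe (cat.), MeOH, rt
Reagents that add atoms: none
Why: Base-catalysed Michael addition in which the malonate anion attacks the enone beta-carbon axially and anti to the isopropenyl group, so that the new stereocentre (the future C5) is set 1,3-trans to it, while the two centres alpha to the ketone equilibrate and are erased later.

Step 3
Reactants: 4 Michael adduct
Product: 6 dimethyl 2-[(1R)-4,6-dimethyl-5-oxocyclohex-3-en-1-yl]propanedioate (epimers at ring C6), via methoxy hydroperoxide 5 (not isolated)
Conditions: O3, CH2Cl2/MeOH, −78 °C; then FeSO4·7H2O, Cu(OAc)2·H2O, −20 °C to rt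
Reagents that add atoms: none
Why: Ozonolytic dealkenylation: ozone cleaves the only C=C bond in methanol to the alpha-methoxy hydroperoxide, FeSO4 reduces it to an alkoxy radical that loses methyl acetate by beta-scission, and Cu(OAc)2 oxidises the resulting ring radical to the alkene, which forms toward the acidic alpha-carbon in conjugation with the ketone, without touching C5.

Step 4
Reactants: 6 malonyl enone, 7 1-chloro-3-iodopropane
Product: 9 dimethyl (4aS,8aR)-4a,6-dimethyl-5-oxo-3,4,4a,5,8,8a-hexahydronaphthalene-1,1(2H)-dicarboxylate, via chloropropyl enone 8 (not isolated)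
Conditions: NaH (1.0 equiv), THF, 0 °C; LDA (1.1 equiv), −78 °C; ICH2CH2CH2Cl, DMPU, −78 to 0 °C; then NaI (cat.), 60 °C
Reagents that add atoms: none
Why: Sequential deprotonation gives a dianion whose last-formed and more basic cross-conjugated ketone enolate (C10) is alkylated first by the iodide end of the dihalide, after which the resting malonate anion (C4) displaces chloride intramolecularly, so that the ring-A bonds C1–C10 and C3–C4 are both made in one flask. The closest known reaction types are the site-selective alkylation of dianions at their most basic centre and the cycloalkylation of malonates with 1,3-dihalides, merged here into a formal [3+3] annulation. Ring A closes at C4 in a 6-exo-tet mode. C10 is set in the intermolecular alkylation, where the electrophile approaches the enolate face anti to the bulky C5 malonate substituent (as in alkylations of 6-alkylcarvone enolates), which places C1 trans to C4 and so gives the trans-fused decalin with the C10 methyl group beta, while C5 is already fixed and C4 carries two identical esters. The step needs chemoselectivity (enolate before malonate, iodide before chloride) and regioselectivity (alpha-prime instead of gamma deprotonation), which are secured by the reactivity gap between the two anions and the two halides and by C8 being sp2, so that C10–H is the only alpha-proton of the ketone. Keeping the malonate deprotonated throughout also blocks retro-Michael loss of malonate from the C10 enolate.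

Step 5
Reactants: 9 bicyclic geminal diester
Product: 10 methyl (4aS,8aS)-4a,6-dimethyl-5-oxo-1,2,3,4,4a,5,8,8a-octahydronaphthalene-1-carboxylate (epimers at C1, that is C4 of the labdane)
Conditions: LiCl, H2O, DMSO, 160 °C
Reagents that add atoms: none
Why: Krapcho dealkoxycarbonylation, in which chloride dealkylates one methyl ester and the carboxylate loses CO2, removes the surplus ester, and the configuration in which C4 is reprotonated is irrelevant because C4 is enolised again in step 7.

Step 6
Reactants: 10 enone monoester
Product: 12 methyl (4aS,8aS)-4a,6-dimethyl-5-{[(trifluoromethyl)sulfonyl]oxy}-1,2,3,4,4a,7,8,8a-octahydronaphthalene-1-carboxylate (epimers at C1), via lithium enolate 11 (not isolated)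
Conditions: LiBH(s-Bu)3 (L-Selectride), THF, −78 °C; PhNTf2, −78 °C to rt
Reagents that add atoms: N-phenylbis(trifluoromethanesulfonimide) (O=S(=O)(N(c1ccccc1)S(=O)(=O)C(F)(F)F)C(F)(F)F)
Why: Conjugate reduction of the alpha-methyl enone by the bulky borohydride (1,4-selective because the carbonyl is flanked by the quaternary C10, as with carvone itself) gives the C8=C9 enolate regiospecifically, and O-sulfonylation with PhNTf2 fixes the tetrasubstituted double bond as the enol triflate without creating a stereocentre.

Step 7
Reactants: 12 enol triflate ester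
Product: 13 methyl (1S,4aS,8aR)-1,4a,6-trimethyl-5-{[(trifluoromethyl)sulfonyl]oxy}-1,2,3,4,4a,7,8,8a-octahydronaphthalene-1-carboxylate
Conditions: LDA, THF/DMPU, −78 °C; MeI, −78 to 0 °C
Reagents that add atoms: iodomethane (CI)
Why: Ester enolate alkylation in which iodomethane approaches the exocyclic C4 enolate on the alpha (equatorial) face, the beta face being screened by the syn-axial C10 methyl group, so that the new methyl group is alpha and the ester ends up axial (beta), which is the C19-ester configuration of the target.

Step 8
Reactants: 14 (E)-3-methylpent-2-en-4-yn-1-ol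
Product: 15 (E)-3-methylpenta-2,4-dien-1-ol
Conditions: H2 (1 atm), Pd/CaCO3 poisoned with Pb(OAc)2 (Lindlar catalyst), quinoline, EtOAc, rt
Reagents that add atoms: none
Why: Lindlar semihydrogenation reduces the terminal alkyne to the vinyl group on the poisoned catalyst and leaves the trisubstituted alkene and its E geometry untouched.

Step 9
Reactants: 13 methylated enol triflate, 15 (E)-3-methylpenta-2,4-dien-1-ol
Product: 17 methyl (1S,4aS,8aR)-5-[(E)-5-hydroxy-3-methylpent-3-en-1-yl]-1,4a,6-trimethyl-1,2,3,4,4a,7,8,8a-octahydronaphthalene-1-carboxylate (methyl 15-hydroxylabda-8,13E-dien-19-oate), via alkylborane 16 (not isolated)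
Conditions: 15, 9-BBN (2.2 equiv), THF, 0 °C to rt; then 13, PdCl2(dppf) (cat.), AsPh3, Cs2CO3, DMF/H2O, 50 °C
Reagents that add atoms: none
Why: B-alkyl Suzuki–Miyaura coupling: 9-BBN first masks the hydroxyl as a borinate and then adds anti-Markovnikov to the only monosubstituted alkene of the diene, and the resulting primary alkylborane couples with the enol triflate with retention of the C8=C9 position and of the E alkene, no stereocentre being formed.

Step 10
Reactants: 17 hydroxy methyl ester
Product: 18 (1S,4aS,8aR)-5-[(E)-5-hydroxy-3-methylpent-3-en-1-yl]-1,4a,6-trimethyl-1,2,3,4,4a,7,8,8a-octahydronaphthalene-1-carboxylic acid (15-hydroxylabda-8,13E-dien-19-oic acid)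
Conditions: NaSEt, DMF, 110 °C; then aqueous HCl
Reagents that add atoms: none
Why: Nucleophilic ester cleavage by SN2 attack of thiolate on the O-methyl group frees the axial C19 acid, whose carbonyl is too hindered for saponification, without affecting any stereocentre or alkene.

Step 11
Reactants: 18 hydroxy acid
Product: 19 (1S,4aS,8aR)-5-[(E)-5-acetoxy-3-methylpent-3-en-1-yl]-1,4a,6-trimethyl-1,2,3,4,4a,7,8,8a-octahydronaphthalene-1-carboxylic acid (15-acetoxylabda-8,13E-dien-19-oic acid, the target)
Conditions: Ac2O, pyridine, DMAP (cat.), CH2Cl2, 0 °C to rt; aqueous NaHCO3 work-up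
Reagents that add atoms: acetic anhydride (CC(=O)OC(C)=O)
Why: DMAP-catalysed O-acetylation is selective for the primary allylic alcohol because the neopentyl tertiary carboxylic acid is acylated at most reversibly, any mixed anhydride being hydrolysed during the aqueous work-up.

**Compound list**

1 | (R)-(−)-carvone, (5R)-2-methyl-5-(prop-1-en-2-yl)cyclohex-2-en-1-one | CC1=CC[C@H](CC1=O)C(C)=C | starting material
2 | (5R,6S)-2,6-dimethyl-5-(prop-1-en-2-yl)cyclohex-2-en-1-one (major epimer drawn) | CC1=CC[C@H]([C@H](C)C1=O)C(C)=C | intermediate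
3 | dimethyl malonate | COC(=O)CC(=O)OC | starting material
4 | dimethyl 2-[(1R,5R)-2,4-dimethyl-3-oxo-5-(prop-1-en-2-yl)cyclohexyl]propanedioate (epimers at ring C2 and C4) | CC1[C@H](C(C(=O)OC)C(=O)OC)C[C@@H](C(C)=C)C(C)C1=O | intermediate
5 | dimethyl 2-[(1R,5R)-5-(1-hydroperoxy-1-methoxyethyl)-2,4-dimethyl-3-oxocyclohexyl]propanedioate (not isolated) | CC1[C@H](C(C(=O)OC)C(=O)OC)C[C@@H](C(C)(OC)OO)C(C)C1=O | intermediate
6 | dimethyl 2-[(1R)-4,6-dimethyl-5-oxocyclohex-3-en-1-yl]propanedioate (epimers at ring C6) | CC1[C@H](C(C(=O)OC)C(=O)OC)CC=C(C)C1=O | intermediate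
7 | 1-chloro-3-iodopropane | ClCCCI | starting material
8 | dimethyl 2-[(1S,6S)-6-(3-chloropropyl)-4,6-dimethyl-5-oxocyclohex-3-en-1-yl]propanedioate (not isolated, present as its malonate anion) | C[C@]1(CCCCl)[C@H](C(C(=O)OC)C(=O)OC)CC=C(C)C1=O | intermediate
9 | dimethyl (4aS,8aR)-4a,6-dimethyl-5-oxo-3,4,4a,5,8,8a-hexahydronaphthalene-1,1(2H)-dicarboxylate | O=C1C(C)=CC[C@H]2C(C(=O)OC)(C(=O)OC)CCC[C@]12C | intermediate
10 | methyl (4aS,8aS)-4a,6-dimethyl-5-oxo-1,2,3,4,4a,5,8,8a-octahydronaphthalene-1-carboxylate (epimers at C1) | O=C1C(C)=CC[C@H]2C(C(=O)OC)CCC[C@]12C | intermediate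
11 | lithium C8=C9 enolate of the saturated keto ester derived from 10 (not isolated) | [Li]OC1=C(C)CC[C@H]2C(C(=O)OC)CCC[C@]12C | intermediate
12 | methyl (4aS,8aS)-4a,6-dimethyl-5-{[(trifluoromethyl)sulfonyl]oxy}-1,2,3,4,4a,7,8,8a-octahydronaphthalene-1-carboxylate (epimers at C1) | O=S(=O)(OC1=C(C)CC[C@H]2C(C(=O)OC)CCC[C@]12C)C(F)(F)F | intermediate
13 | methyl (1S,4aS,8aR)-1,4a,6-trimethyl-5-{[(trifluoromethyl)sulfonyl]oxy}-1,2,3,4,4a,7,8,8a-octahydronaphthalene-1-carboxylate | O=S(=O)(OC1=C(C)CC[C@H]2[C@@](C)(C(=O)OC)CCC[C@]12C)C(F)(F)F | intermediate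
14 | (E)-3-methylpent-2-en-4-yn-1-ol | OC/C=C(\C)C#C | starting material
15 | (E)-3-methylpenta-2,4-dien-1-ol | OC/C=C(\C)C=C | intermediate
16 | 9-[(E)-5-(9-borabicyclo[3.3.1]nonan-9-yloxy)-3-methylpent-3-en-1-yl]-9-borabicyclo[3.3.1]nonane (not isolated) | C\C(CCB1C2CCCC1CCC2)=C/COB1C2CCCC1CCC2 | intermediate
17 | methyl (1S,4aS,8aR)-5-[(E)-5-hydroxy-3-methylpent-3-en-1-yl]-1,4a,6-trimethyl-1,2,3,4,4a,7,8,8a-octahydronaphthalene-1-carboxylate | OC/C=C(\C)CCC1=C(C)CC[C@H]2[C@@](C)(C(=O)OC)CCC[C@]12C | intermediate
18 | (1S,4aS,8aR)-5-[(E)-5-hydroxy-3-methylpent-3-en-1-yl]-1,4a,6-trimethyl-1,2,3,4,4a,7,8,8a-octahydronaphthalene-1-carboxylic acid | OC/C=C(\C)CCC1=C(C)CC[C@H]2[C@@](C)(C(=O)O)CCC[C@]12C | intermediate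
19 | (1S,4aS,8aR)-5-[(E)-5-acetoxy-3-methylpent-3-en-1-yl]-1,4a,6-trimethyl-1,2,3,4,4a,7,8,8a-octahydronaphthalene-1-carboxylic acid (4S,5R,10S in labdane numbering) | CC(=O)OC/C=C(\C)CCC1=C(C)CC[C@H]2[C@@](C)(C(=O)O)CCC[C@]12C | target

Stereochemical account: C5 is set in step 2 (relayed from the carvone stereocentre, which is destroyed in step 3), C10 in step 4, C4 in step 7, and the 13E alkene is carried from 14.

Total step count: 11. Longest linear sequence: 10 steps (steps 1–7 and 9–11); step 8 prepares the side-chain partner.

**Steps most likely to fail and their fallbacks**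

Step 4 (key step). Alkylation of the congested tetrasubstituted C10 enolate by an unactivated primary iodide may be slow. Proton transfer to the extended gamma-dienolate, or alkylation at the malonate carbon first (which would then close the cis-fused ring), could then compete. Fallback: starting from 6, the same dianion is quenched at −78 °C with the far more reactive allyl bromide, which should give, under the same facial control, dimethyl 2-[(1S,6S)-4,6-dimethyl-5-oxo-6-(prop-2-en-1-yl)cyclohex-3-en-1-yl]propanedioate F1. Peroxide-initiated anti-Markovnikov addition of HBr to the terminal alkene then gives dimethyl 2-[(1S,6S)-6-(3-bromopropyl)-4,6-dimethyl-5-oxocyclohex-3-en-1-yl]propanedioate F2. Cs2CO3 in DMF closes ring A by intramolecular malonate alkylation, which returns to 9.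

Step 9. Oxidative addition and transmetalation at the tetrasubstituted enol triflate next to the quaternary C10 may be too slow, so that protodeboronation or beta-hydride elimination of the alkylborane takes over. Fallback: from 13 the hindered bond is made as an sp2–sp2 bond instead. Stille coupling with tributyl(vinyl)stannane (Pd(PPh3)4, LiCl, THF, reflux) should give methyl (1S,4aS,8aR)-5-ethenyl-1,4a,6-trimethyl-1,2,3,4,4a,7,8,8a-octahydronaphthalene-1-carboxylate F3. 9-BBN adds to its terminal vinyl carbon to give the primary alkylborane methyl (1S,4aS,8aR)-5-[2-(9-borabicyclo[3.3.1]nonan-9-yl)ethyl]-1,4a,6-trimethyl-1,2,3,4,4a,7,8,8a-octahydronaphthalene-1-carboxylate F4, used in solution. Its Suzuki–Miyaura coupling with the known vinyl iodide (E)-3-iodobut-2-en-1-ol F5 (PdCl2(dppf), Cs2CO3, DMF/H2O) forms the unhindered C12–C13 bond with retention of alkene geometry and returns to 17.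

Step 3. The copper-mediated oxidation of the ring radical may lose the beta-hydrogen from C6 instead of C8, giving the non-conjugated alkene, or the radical may simply abstract hydrogen. Fallback: from 4, ozonolysis in CH2Cl2/MeOH followed by Ac2O, Et3N and DMAP (Criegee rearrangement) converts the isopropenyl group, with retention, into dimethyl 2-[(1R,5R)-5-acetoxy-2,4-dimethyl-3-oxocyclohexyl]propanedioate F6. DBU then eliminates acetic acid through the C8 enolate (E1cB), which can place the double bond only at C7=C8, and returns to 6.

Further compounds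
F1 | step 4 | dimethyl 2-[(1S,6S)-4,6-dimethyl-5-oxo-6-(prop-2-en-1-yl)cyclohex-3-en-1-yl]propanedioate | C[C@]1(CC=C)[C@H](C(C(=O)OC)C(=O)OC)CC=C(C)C1=O
F2 | step 4 | dimethyl 2-[(1S,6S)-6-(3-bromopropyl)-4,6-dimethyl-5-oxocyclohex-3-en-1-yl]propanedioate | C[C@]1(CCCBr)[C@H](C(C(=O)OC)C(=O)OC)CC=C(C)C1=O
F3 | step 9 | methyl (1S,4aS,8aR)-5-ethenyl-1,4a,6-trimethyl-1,2,3,4,4a,7,8,8a-octahydronaphthalene-1-carboxylate | C=CC1=C(C)CC[C@H]2[C@@](C)(C(=O)OC)CCC[C@]12C
F4 | step 9 | methyl (1S,4aS,8aR)-5-[2-(9-borabicyclo[3.3.1]nonan-9-yl)ethyl]-1,4a,6-trimethyl-1,2,3,4,4a,7,8,8a-octahydronaphthalene-1-carboxylate | C1CCC2CCCC1B2CCC3=C(C)CC[C@H]4[C@@](C)(C(=O)OC)CCC[C@]34C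
F5 | step 9 | (E)-3-iodobut-2-en-1-ol | OC/C=C(\C)I
F6 | step 3 | dimethyl 2-[(1R,5R)-5-acetoxy-2,4-dimethyl-3-oxocyclohexyl]propanedioate (epimers at ring C2 and C4) | CC1[C@H](C(C(=O)OC)C(=O)OC)C[C@@H](OC(C)=O)C(C)C1=O
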